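The synthesis rests on disconnecting the C7–C11 bond of the γ-lactone. A diethylphosphonoacetate carbanion bound to O6 opens a cis C7–C8 epoxide at C7 from the rear, so that a single operation closes the trans-fused lactone ring (C6, O6, C12, C11, C7), sets C7 and releases O8 as the only free hydroxyl. It exploits the contiguous O6 / C11-on-C7 / O8 array on C6–C7–C8 of the ten-membered carbocycle, where C11 is trans to both oxygens. The precursor is the furanone-bridged macrocyclic epoxide carrying the phosphonoacetate on O6 and a TBS ether on O9, assembled from a citramalate-derived lactone and a syn-aldol-derived enyne by alkynylation, furanone closure and ring-closing metathesis.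

Key step: step 16

Remarks on the chemistry (assumptions)
- Numbering: C1 is the furanone enol-ether carbon (bonded to the ring oxygen and C10), C2 the furanone CH, C3 the furanone carbonyl, C4 the quaternary methyl-bearing carbon, C5 the CH2, C6 the lactone O–CH, C7 the ring-fusion CH, C8 the ester carbinol, C9 the free carbinol, C10 the CH–CH3, and C11/C12/C13 the lactone α-carbon, carbonyl and exocyclic methylene. O-n is the oxygen on C-n.
- Structure check: the target is (4R,6S,7R,8S,9S,10S). The key-step precursor and product, as drawn in the list, carry the target configuration at C4, C6, C8, C9 and C10 and differ at C7 by the inversion the SN2 opening requires, so neither needed correction. The C7 descriptor changes from S to R on methacrylation only because the CIP priorities change.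
- C9/C10: O9 and the C10 methyl are syn, so both centres are set together by an Evans syn-aldol. An entry from methyl 3-hydroxy-2-methylpropanoate would need the (R)-ester in the robust sequence (ester carbon to C9, hydroxymethyl carbon to the alkyne); the (S)-ester fits only a sequence through configurationally labile 2-methylbut-3-ynal, and either way C9 would rest on an unselective vinyl addition.
- C6: O6 is 1,3-syn to O4 across a quaternary centre, which substrate-controlled addition to a C6 aldehyde cannot be relied on to deliver. C6 is therefore set by catalyst-controlled transfer hydrogenation of an ynone; the propenyl group left after semihydrogenation is lost as propene in the metathesis.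
- Step 3 assumes the usual sense of induction (the (S,S)-catalyst giving the (S)-propargylic alcohol); were it opposite, the enantiomeric catalyst would be used.

Step 1
Reactants: 1 (R)-citramalic acid
Product: 2 2-[(4R)-2,2,4-trimethyl-5-oxo-1,3-dioxolan-4-yl]acetic acid
Conditions: 2,2-dimethoxypropane, TsOH·H2O (cat.), rt
Reagents that add atoms: 2,2-dimethoxypropane, COC(C)(C)OC
Why: Acid-catalysed acetonide formation ties the tertiary hydroxyl and its geminal carboxyl into a dioxolanone, which differentiates the two carboxyls and leaves the C4 stereocentre untouched.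

Step 2
Reactants: 2 2-[(4R)-2,2,4-trimethyl-5-oxo-1,3-dioxolan-4-yl]acetic acid
Product: 4 (5R)-2,2,5-trimethyl-5-(2-oxopent-3-yn-1-yl)-1,3-dioxolan-4-one, via acyl chloride 3 (not isolated)
Conditions: (COCl)2, DMF (cat.), CH2Cl2, 0 °C → rt; then propyne, PdCl2(PPh3)2 (2 mol%), CuI (4 mol%), Et3N, THF, rt
Reagents that add atoms: propyne, CC#C
Why: Acyl Sonogashira coupling of the acid chloride with a terminal alkyne gives the ynone under near-neutral conditions that the hindered dioxolanone carbonyl should tolerate.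

Step 3
Reactants: 4 (5R)-2,2,5-trimethyl-5-(2-oxopent-3-yn-1-yl)-1,3-dioxolan-4-one
Product: 6 (3R,5S)-3-hydroxy-3-methyl-5-(prop-1-yn-1-yl)oxolan-2-one, via hydroxy dioxolanone 5 (not isolated)
Conditions: Ru[(S,S)-TsNCHPhCHPhNH](p-cymene) (1 mol%), iPrOH, rt; then TsOH·H2O (cat.), CH2Cl2, rt
Reagents that add atoms: none
Why: Noyori asymmetric transfer hydrogenation of the alkynyl ketone sets C6 as S under catalyst control, independent of the remote C4 centre, and the acid then closes the γ-lactone onto the dioxolanone carbonyl with loss of acetone.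

Step 4
Reactants: 6 (3R,5S)-3-hydroxy-3-methyl-5-(prop-1-yn-1-yl)oxolan-2-one
Product: 7 (3R,5S)-3-hydroxy-3-methyl-5-[(1Z)-prop-1-en-1-yl]oxolan-2-one
Conditions: H2 (1 atm), Pd/CaCO3 poisoned with Pb(OAc)2, quinoline, EtOAc, rt
Reagents that add atoms: none
Why: Lindlar semihydrogenation adds hydrogen syn to give the Z-propenyl group that later serves as the metathesis handle.

Step 5
Reactants: 7 (3R,5S)-3-hydroxy-3-methyl-5-[(1Z)-prop-1-en-1-yl]oxolan-2-one
Product: 8 (3R,5S)-3-methyl-5-[(1Z)-prop-1-en-1-yl]-3-[(trimethylsilyl)oxy]oxolan-2-one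
Conditions: N-(trimethylsilyl)imidazole, CH2Cl2, rt
Reagents that add atoms: N-(trimethylsilyl)imidazole, C[Si](C)(C)n1ccnc1
Why: Silylation of the tertiary alcohol removes the only acidic proton of the lactone before the acetylide addition.

Step 6
Reactants: 9 (4S)-4-benzyl-3-propanoyl-1,3-oxazolidin-2-one; 10 acrolein
Product: 11 (4S)-4-benzyl-3-[(2S,3R)-3-hydroxy-2-methylpent-4-enoyl]-1,3-oxazolidin-2-one
Conditions: Bu2BOTf, iPr2NEt, CH2Cl2, 0 °C; then 10, −78 → 0 °C; then pH 7 buffer, MeOH, 30% H2O2, 0 °C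
Reagents that add atoms: none
Why: Evans syn-aldol, in which the Z-boron enolate reacts through a closed chair transition state on the face away from the benzyl group, sets C10 (2S) and C9 (3R) together in the syn relationship.

Step 7
Reactants: 11 (4S)-4-benzyl-3-[(2S,3R)-3-hydroxy-2-methylpent-4-enoyl]-1,3-oxazolidin-2-one
Product: 12 (4S)-4-benzyl-3-[(2S,3R)-3-{[tert-butyl(dimethyl)silyl]oxy}-2-methylpent-4-enoyl]-1,3-oxazolidin-2-one
Conditions: TBSOTf, 2,6-lutidine, CH2Cl2, −78 → 0 °C
Reagents that add atoms: tert-butyldimethylsilyl triflate, CC(C)(C)[Si](C)(C)OS(=O)(=O)C(F)(F)F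
Why: Silyl triflate protection of the secondary alcohol installs the O9 ether that is carried to the last step and prevents retro-aldol cleavage.

Step 8
Reactants: 12 (4S)-4-benzyl-3-[(2S,3R)-3-{[tert-butyl(dimethyl)silyl]oxy}-2-methylpent-4-enoyl]-1,3-oxazolidin-2-one
Product: 13 (2R,3R)-3-{[tert-butyl(dimethyl)silyl]oxy}-2-methylpent-4-en-1-ol
Conditions: LiBH4, MeOH (1 equiv), THF, 0 °C
Reagents that add atoms: none
Why: Reductive cleavage of the imide with LiBH4 releases the primary alcohol and the recoverable auxiliary without touching the silyl ether or the alkene.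

Step 9
Reactants: 13 (2R,3R)-3-{[tert-butyl(dimethyl)silyl]oxy}-2-methylpent-4-en-1-ol
Product: 14 (2S,3R)-3-{[tert-butyl(dimethyl)silyl]oxy}-2-methylpent-4-enal
Conditions: Dess–Martin periodinane, pyridine, CH2Cl2, 0 °C → rt
Reagents that add atoms: none
Why: Dess–Martin oxidation under buffered conditions gives the α-methyl aldehyde without epimerisation, and it is used at once.

Step 10
Reactants: 14 (2S,3R)-3-{[tert-butyl(dimethyl)silyl]oxy}-2-methylpent-4-enal
Product: 15 tert-butyl(dimethyl){[(3R,4R)-4-methylhex-1-en-5-yn-3-yl]oxy}silane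
Conditions: dimethyl (1-diazo-2-oxopropyl)phosphonate, K2CO3, MeOH, 0 °C → rt
Reagents that add atoms: dimethyl (1-diazo-2-oxopropyl)phosphonate, CC(=O)C(=[N+]=[N-])P(=O)(OC)OC
Why: Ohira–Bestmann (Seyferth–Gilbert) homologation converts the aldehyde into the terminal alkyne with one added carbon (C2) under carbonate conditions mild enough to preserve C10.

Step 11
Reactants: 15 tert-butyl(dimethyl){[(3R,4R)-4-methylhex-1-en-5-yn-3-yl]oxy}silane; 8 (3R,5S)-3-methyl-5-[(1Z)-prop-1-en-1-yl]-3-[(trimethylsilyl)oxy]oxolan-2-one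
Product: 17 (3R,4R,8R,10S,11Z)-3-{[tert-butyl(dimethyl)silyl]oxy}-8,10-dihydroxy-4,8-dimethyltrideca-1,11-dien-5-yn-7-one, via TMS ynone 16 (not isolated)
Conditions: n-BuLi, THF, −78 °C; then 8, −78 → −30 °C; AcOH; then citric acid (cat.), MeOH, rt
Reagents that add atoms: none
Why: The lithium acetylide adds once to the lactone carbonyl (nucleophilic acyl substitution), since the lactone has no α-hydrogen and its lactolate does not collapse before the quench, and acidic methanol then strips the TMS ether.

Step 12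
Reactants: 17 (3R,4R,8R,10S,11Z)-3-{[tert-butyl(dimethyl)silyl]oxy}-8,10-dihydroxy-4,8-dimethyltrideca-1,11-dien-5-yn-7-one
Product: 18 (2R)-5-[(2S,3R)-3-{[tert-butyl(dimethyl)silyl]oxy}pent-4-en-2-yl]-2-[(2S,3Z)-2-hydroxypent-3-en-1-yl]-2-methylfuran-3(2H)-one
Conditions: Et2NH, EtOH, rt
Reagents that add atoms: none
Why: Amine-mediated 5-endo-dig oxa-Michael cyclisation of the α'-hydroxy ynone (conjugate addition of Et2NH, attack of the tertiary hydroxyl at C1, loss of the amine) gives the 3(2H)-furanone with C4 and C10 unchanged.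

Step 13
Reactants: 18 (2R)-5-[(2S,3R)-3-{[tert-butyl(dimethyl)silyl]oxy}pent-4-en-2-yl]-2-[(2S,3Z)-2-hydroxypent-3-en-1-yl]-2-methylfuran-3(2H)-one
Product: 19 (2S,3R,4Z,6S,8R)-3-{[tert-butyl(dimethyl)silyl]oxy}-6-hydroxy-2,8-dimethyl-11-oxabicyclo[6.2.1]undeca-1(10),4-dien-9-one
Conditions: (H2IMes)(PCy3)Cl2Ru=CHPh (second-generation Grubbs catalyst, 10 mol%), 1,4-benzoquinone (10 mol%), toluene (1 mM), 80 °C
Reagents that add atoms: none
Why: Ring-closing metathesis between the vinyl and propenyl groups expels propene, and the nine-membered oxa-bridged ring that forms can hold only the Z C7=C8 alkene, while benzoquinone suppresses hydride-induced isomerisation of the allylic alcohol.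

Step 14
Reactants: 19 (2S,3R,4Z,6S,8R)-3-{[tert-butyl(dimethyl)silyl]oxy}-6-hydroxy-2,8-dimethyl-11-oxabicyclo[6.2.1]undeca-1(10),4-dien-9-one
Product: 20 epoxy alcohol (cis-7,8-epoxide of 19 on the face of the 6-OH; 4R,6S,7S,8S,9S,10S)
Conditions: VO(acac)2 (5 mol%), t-BuOOH (decane solution), CH2Cl2, 0 °C → rt
Reagents that add atoms: tert-butyl hydroperoxide, CC(C)(C)OO
Why: Hydroxyl-directed epoxidation through the vanadate ester of the C6 alcohol delivers oxygen to the alkene face syn to O6, as established for medium-ring Z-cycloalkenols and reinforced by the C9 silyloxy group on the other face, which sets C7 and C8 as the cis-epoxide.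

Step 15
Reactants: 20 epoxy alcohol; 21 diethylphosphonoacetic acid
Product: 22 6-O-[(diethoxyphosphoryl)acetyl] epoxide (key-step precursor; 4R,6S,7S,8S,9S,10S)
Conditions: DCC, DMAP (cat.), CH2Cl2, 0 °C → rt
Reagents that add atoms: none
Why: Steglich esterification acylates the only free hydroxyl (O6) under neutral conditions that leave the epoxide intact.

Step 16
Reactants: 22 6-O-[(diethoxyphosphoryl)acetyl] epoxide
Product: 23 trans-fused α-(diethoxyphosphoryl) γ-lactone with free 8-OH and 9-OTBS (4R,6S,7S,8S,9S,10S,11R)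
Conditions: Cs2CO3 (1.2 equiv), MeCN, 0 °C → rt; AcOH quench
Reagents that add atoms: none
Why: Proposed new method: Cs2CO3 deprotonates the phosphonoacetate (more acidic than any furanone C–H), and the stabilised carbanion attacks C7 from the face opposite the epoxide oxygen in an intramolecular SN2 step that forms C7–C11 and expels the C8 alkoxide, which is at once protonated by the more acidic α-phosphono lactone C–H; the closest known reactions are the C2-selective opening of 2,3-epoxy alcohol derivatives by O-tethered carbamate or imidate nucleophiles and the intermolecular alkylation of phosphonoacetate anions by epoxides. The γ-lactone ring (C6, O6, C12, C11, C7) closes in a 5-exo-tet mode, the breaking C7–O bond lying outside the new ring. C7 is set by inversion, so its configuration follows from the epoxide made in step 14; C11 forms as an epimerisable phosphonate-bearing centre, expected with phosphorus trans to C8, and is erased in step 17. The step needs C7-over-C8 regioselectivity, which the two-atom O6–C12 tether secures because attack at C8 would demand a six-membered ring and an unattainable rear trajectory; it also needs the tether to reach the rear of C7, which the trans ring fusion should permit once the C5–C6–C7–C8 torsion opens beyond about 120°. Chemoselectivity rests on the low basicity of carbonate, and staying at or below room temperature should keep phosphoryl transfer to the new alkoxide (the cyclopropanation pathway), translactonisation to O8 and silyl migration from O9 from competing.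

Step 17
Reactants: 23 trans-fused α-(diethoxyphosphoryl) γ-lactone
Product: 24 α-methylene γ-lactone with free 8-OH and 9-OTBS (4R,6S,7S,8S,9S,10S)
Conditions: 37% aq. HCHO, K2CO3, THF, 0 °C
Reagents that add atoms: formaldehyde, C=O
Why: Horner–Wadsworth–Emmons methylenation of the α-phosphono lactone with formaldehyde under mild aqueous carbonate installs C13 and removes the transient C11 stereocentre.

Step 18
Reactants: 24 α-methylene γ-lactone with free 8-OH
Product: 25 8-O-methacrylate with 9-OTBS (4R,6S,7R,8S,9S,10S)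
Conditions: methacrylic anhydride, Et3N, DMAP, CH2Cl2, 0 °C → rt
Reagents that add atoms: methacrylic anhydride, C=C(C)C(=O)OC(=O)C(C)=C
Why: DMAP-catalysed acylation esterifies the sole free hydroxyl (O8), so the position of the methacrylate is not in question.

Step 19
Reactants: 25 8-O-methacrylate with 9-OTBS
Product: 26 CNP0195404.1 (4R,6S,7R,8S,9S,10S)
Conditions: HF·pyridine, pyridine, THF, 0 °C → rt
Reagents that add atoms: none
Why: Acidic fluoride cleaves the secondary TBS ether without base, which should avoid O8-to-O9 acyl migration and conjugate addition to the two unsaturated esters.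

Compound list
1 | (R)-citramalic acid, (2R)-2-hydroxy-2-methylbutanedioic acid | OC(=O)[C@@](C)(CC(=O)O)O | starting material
2 | 2-[(4R)-2,2,4-trimethyl-5-oxo-1,3-dioxolan-4-yl]acetic acid | CC1(C)OC(=O)[C@@](C)(CC(=O)O)O1 | intermediate
3 | 2-[(4R)-2,2,4-trimethyl-5-oxo-1,3-dioxolan-4-yl]acetyl chloride | CC1(C)OC(=O)[C@@](C)(CC(=O)Cl)O1 | intermediate (not isolated)
4 | (5R)-2,2,5-trimethyl-5-(2-oxopent-3-yn-1-yl)-1,3-dioxolan-4-one | CC1(C)OC(=O)[C@@](C)(CC(=O)C#CC)O1 | intermediate
5 | (5R)-5-[(2S)-2-hydroxypent-3-yn-1-yl]-2,2,5-trimethyl-1,3-dioxolan-4-one | CC1(C)OC(=O)[C@@](C)(C[C@H](O)C#CC)O1 | intermediate (not isolated)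
6 | (3R,5S)-3-hydroxy-3-methyl-5-(prop-1-yn-1-yl)oxolan-2-one | O=C1O[C@H](C#CC)C[C@@]1(C)O | intermediate
7 | (3R,5S)-3-hydroxy-3-methyl-5-[(1Z)-prop-1-en-1-yl]oxolan-2-one | O=C1O[C@H](/C=C\C)C[C@@]1(C)O | intermediate
8 | (3R,5S)-3-methyl-5-[(1Z)-prop-1-en-1-yl]-3-[(trimethylsilyl)oxy]oxolan-2-one | O=C1O[C@H](/C=C\C)C[C@@]1(C)O[Si](C)(C)C | intermediate
9 | (4S)-4-benzyl-3-propanoyl-1,3-oxazolidin-2-one | CCC(=O)N1[C@@H](Cc2ccccc2)COC1=O | starting material
10 | acrolein (prop-2-enal) | C=CC=O | starting material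
11 | (4S)-4-benzyl-3-[(2S,3R)-3-hydroxy-2-methylpent-4-enoyl]-1,3-oxazolidin-2-one | C=C[C@@H](O)[C@H](C)C(=O)N1[C@@H](Cc2ccccc2)COC1=O | intermediate
12 | (4S)-4-benzyl-3-[(2S,3R)-3-{[tert-butyl(dimethyl)silyl]oxy}-2-methylpent-4-enoyl]-1,3-oxazolidin-2-one | C=C[C@@H](O[Si](C)(C)C(C)(C)C)[C@H](C)C(=O)N1[C@@H](Cc2ccccc2)COC1=O | intermediate
13 | (2R,3R)-3-{[tert-butyl(dimethyl)silyl]oxy}-2-methylpent-4-en-1-ol | C=C[C@@H](O[Si](C)(C)C(C)(C)C)[C@H](C)CO | intermediate
14 | (2S,3R)-3-{[tert-butyl(dimethyl)silyl]oxy}-2-methylpent-4-enal | C=C[C@@H](O[Si](C)(C)C(C)(C)C)[C@H](C)C=O | intermediate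
15 | tert-butyl(dimethyl){[(3R,4R)-4-methylhex-1-en-5-yn-3-yl]oxy}silane | C=C[C@@H](O[Si](C)(C)C(C)(C)C)[C@H](C)C#C | intermediate
16 | (3R,4R,8R,10S,11Z)-3-{[tert-butyl(dimethyl)silyl]oxy}-10-hydroxy-4,8-dimethyl-8-[(trimethylsilyl)oxy]trideca-1,11-dien-5-yn-7-one | C=C[C@@H](O[Si](C)(C)C(C)(C)C)[C@H](C)C#CC(=O)[C@](C)(O[Si](C)(C)C)C[C@H](O)/C=C\C | intermediate (not isolated)
17 | (3R,4R,8R,10S,11Z)-3-{[tert-butyl(dimethyl)silyl]oxy}-8,10-dihydroxy-4,8-dimethyltrideca-1,11-dien-5-yn-7-one | C=C[C@@H](O[Si](C)(C)C(C)(C)C)[C@H](C)C#CC(=O)[C@](C)(O)C[C@H](O)/C=C\C | intermediate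
18 | (2R)-5-[(2S,3R)-3-{[tert-butyl(dimethyl)silyl]oxy}pent-4-en-2-yl]-2-[(2S,3Z)-2-hydroxypent-3-en-1-yl]-2-methylfuran-3(2H)-one | C=C[C@@H](O[Si](C)(C)C(C)(C)C)[C@H](C)C1=CC(=O)[C@@](C)(C[C@H](O)/C=C\C)O1 | intermediate
19 | (2S,3R,4Z,6S,8R)-3-{[tert-butyl(dimethyl)silyl]oxy}-6-hydroxy-2,8-dimethyl-11-oxabicyclo[6.2.1]undeca-1(10),4-dien-9-one (route numbering 4R,6S,7Z,9R,10S) | C1[C@H](O)/C=C\[C@@H](O[Si](C)(C)C(C)(C)C)[C@H](C)C2=CC(=O)[C@]1(C)O2 | intermediate
20 | epoxy alcohol: cis-7,8-epoxide of 19 on the face of the 6-OH, 9-OTBS (4R,6S,7S,8S,9S,10S) | O[C@H]1C[C@@]2(C)OC(=CC2=O)[C@@H](C)[C@H](O[Si](C)(C)C(C)(C)C)[C@H]3O[C@@H]13 | intermediate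
21 | diethylphosphonoacetic acid | CCOP(=O)(OCC)CC(=O)O | starting material
22 | key-step precursor: 6-O-[(diethoxyphosphoryl)acetyl] derivative of 20 (4R,6S,7S,8S,9S,10S) | CCOP(=O)(OCC)CC(=O)O[C@H]1C[C@@]2(C)OC(=CC2=O)[C@@H](C)[C@H](O[Si](C)(C)C(C)(C)C)[C@H]3O[C@@H]13 | intermediate
23 | key-step product: trans-fused γ-lactone (O6–C12, C11–C7) bearing P(O)(OEt)2 on C11, free 8-OH, 9-OTBS (4R,6S,7S,8S,9S,10S,11R) | CCOP(=O)(OCC)[C@H]1C(=O)O[C@H]2C[C@@]3(C)OC(=CC3=O)[C@@H](C)[C@H](O[Si](C)(C)C(C)(C)C)[C@@H](O)[C@H]12 | intermediate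
24 | α-methylene γ-lactone, free 8-OH, 9-OTBS (4R,6S,7S,8S,9S,10S) | C=C1C(=O)O[C@H]2C[C@@]3(C)OC(=CC3=O)[C@@H](C)[C@H](O[Si](C)(C)C(C)(C)C)[C@@H](O)[C@H]12 | intermediate
25 | 8-O-methacrylate of 24, 9-OTBS (4R,6S,7R,8S,9S,10S) | C=C(C)C(=O)O[C@@H]1[C@@H](O[Si](C)(C)C(C)(C)C)[C@H](C)C2=CC(=O)[C@@](C)(C[C@@H]3OC(=O)C(=C)[C@@H]13)O2 | intermediate
26 | CNP0195404.1 (4R,6S,7R,8S,9S,10S) | C=C(C)C(=O)O[C@@H]1[C@@H](O)[C@H](C)C2=CC(=O)[C@@](C)(C[C@@H]3OC(=O)C(=C)[C@@H]13)O2 | target

Total step count: 19. Longest linear sequence: 14 steps (steps 1–5 or 6–10, then 11–19).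

Steps most likely to fail

1. Step 16 (Proposed new method). What may go wrong: the tethered carbanion may not reach the rear of C7 in the accessible ring conformations, or base-induced side processes (translactonisation to O8, phosphoryl transfer, silyl migration) may outrun a slow alkylation. Fallback with known chemistry, setting out from 20 and rejoining at 25: the C6 hydroxyl of 20 is silylated (TESCl, imidazole, DMF) to the triethylsilyl ether F1. The epoxide is then opened intermolecularly with LiC≡CH and BF3·OEt2 in THF at −78 °C (epoxide alkynylation), anti attack being expected at C7 because C8 is screened by the adjacent silyloxy-bearing C9, to give the homopropargylic alcohol F2. The liberated C8 hydroxyl is esterified with methacrylic anhydride (Et3N, DMAP) to the methacrylate F3. The TES group is removed selectively (HF·pyridine, pyridine, THF, 0 °C) to the hydroxy alkyne F4. Palladium-catalysed cyclocarbonylation of this homopropargylic alcohol (PdCl2, SnCl2, PPh3, CO, MeCN, 75 °C) then closes the α-methylene lactone onto O6, which is 25.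

2. Step 13. What may go wrong: oligomerisation by intermolecular metathesis, failure of the strained bridged ring to close, or isomerisation of the allylic alcohol by ruthenium hydrides. Fallback, setting out from 18 and rejoining at 19: the C6 hydroxyl is silylated (TESCl, imidazole) to the bis-silyl ether F5. Lemieux–Johnson cleavage of both side-chain alkenes (OsO4 cat., NaIO4, 2,6-lutidine, dioxane/H2O) gives the dialdehyde F6. Intramolecular pinacol coupling with SmI2 (THF, high dilution), which should spare the vinylogous-ester carbonyl, closes the ring as the cis-diol F7. Thiocarbonyldiimidazole converts this into the cyclic thionocarbonate F8, and Corey–Winter elimination (P(OMe)3, heat), a stereospecific syn process, gives the Z-cycloalkene F9. TES removal (HF·pyridine, pyridine, THF, 0 °C) returns 19.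

3. Step 14. What may go wrong: poor facial selectivity, the oxidant attacking the peripheral face anti to the hydroxyl instead of the directed face, or oxidation of the allylic alcohol to the enone. Fallback, setting out from 19 and rejoining at 20: NBS in aqueous THF forms the bromonium ion on the sterically preferred face and water opens it anti, giving the bromohydrin F10 (C7–OH on the O6 face, C8–Br on the opposite face). K2CO3 in MeOH then closes the epoxide by displacement of bromide with inversion, which places the epoxide oxygen on the face that direct attack would miss and gives 20.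

Further compounds
F1 | step 16 | 6-O-triethylsilyl ether of epoxy alcohol 20 | CC[Si](CC)(CC)O[C@H]1C[C@@]2(C)OC(=CC2=O)[C@@H](C)[C@H](O[Si](C)(C)C(C)(C)C)[C@H]3O[C@@H]13
F2 | step 16 | 7-ethynyl-8-hydroxy compound (C7 inverted, 6-OTES, 9-OTBS) | CC[Si](CC)(CC)O[C@H]1C[C@@]2(C)OC(=CC2=O)[C@@H](C)[C@H](O[Si](C)(C)C(C)(C)C)[C@@H](O)[C@@H]1C#C
F3 | step 16 | 8-O-methacrylate of F2 | CC[Si](CC)(CC)O[C@H]1C[C@@]2(C)OC(=CC2=O)[C@@H](C)[C@H](O[Si](C)(C)C(C)(C)C)[C@@H](OC(=O)C(C)=C)[C@@H]1C#C
F4 | step 16 | 7-ethynyl-6-hydroxy 8-O-methacrylate (9-OTBS) | O[C@H]1C[C@@]2(C)OC(=CC2=O)[C@@H](C)[C@H](O[Si](C)(C)C(C)(C)C)[C@@H](OC(=O)C(C)=C)[C@@H]1C#C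
F5 | step 13 | 6-O-triethylsilyl ether of furanone 18 | C=C[C@@H](O[Si](C)(C)C(C)(C)C)[C@H](C)C1=CC(=O)[C@@](C)(C[C@H](O[Si](CC)(CC)CC)/C=C\C)O1
F6 | step 13 | C7/C8 dialdehyde (6-OTES, 9-OTBS) | O=C[C@@H](O[Si](C)(C)C(C)(C)C)[C@H](C)C1=CC(=O)[C@@](C)(C[C@H](O[Si](CC)(CC)CC)C=O)O1
F7 | step 13 | macrocyclic cis-7,8-diol (6-OTES, 9-OTBS) | CC[Si](CC)(CC)O[C@H]1C[C@@]2(C)OC(=CC2=O)[C@@H](C)[C@H](O[Si](C)(C)C(C)(C)C)[C@@H](O)[C@H]1O
F8 | step 13 | cyclic 7,8-thionocarbonate of F7 | CC[Si](CC)(CC)O[C@H]1C[C@@]2(C)OC(=CC2=O)[C@@H](C)[C@H](O[Si](C)(C)C(C)(C)C)[C@H]3OC(=S)O[C@@H]13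
F9 | step 13 | 6-O-triethylsilyl ether of macrocyclic alkene 19 | C1[C@H](O[Si](CC)(CC)CC)/C=C\[C@@H](O[Si](C)(C)C(C)(C)C)[C@H](C)C2=CC(=O)[C@]1(C)O2
F10 | step 14 | 8-bromo-6,7-diol bromohydrin (9-OTBS) | O[C@H]1C[C@@]2(C)OC(=CC2=O)[C@@H](C)[C@H](O[Si](C)(C)C(C)(C)C)[C@H](Br)[C@H]1O
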